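Count in percent of the starting material charged, the unit your question comes in, and test your hunch by treating target and isomer of the product as two tanks joined by a pipe.

| setting | zeta | delta | flask |
|---|---|---|---|
| starting material | 0.50 mM | 0.75 mM | 0.50 mM |
| partner | 0.75 mM | 0.75 mM | 0.750 mM |
| protic impurity | 0.010 mM | 0.010 mM | 0.0100 mM |
| free catalyst | 5 µM | 5 µM | 5.0 µM |
| temperature | 20 °C | 26 °C | 20 °C |
| remark | the very flask that is asked about, followed so far | run made earlier |  |
| time |  |  | 12 min |

| zeta: time / min | zeta: target / % | delta: time / min | delta: target / % |
|---|---|---|---|
| 0.833 | 38 | 0.250 | 16 |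
| 1.33 | 53 | 0.667 | 31 |
| 2.00 | 62 | 1.33 | 46 |
| 2.50 | 63 | 2.00 | 53 |
| 4.00 | 69 | 2.50 | 58 |
| 6.00 | 65 | 3.00 | 60 |
| 10.0 | 66 | 4.00 | 60 |

(each reading ± 1.5 percentage points)

- removed target is counted in
- what was read earlier has a scatter of 1.5 percentage points, one standard deviation
- on the list of suspects stand: partner + free catalyst -> catalyst intermediate A; catalyst intermediate B -> free catalyst + target; starting material + free catalyst -> spent catalyst; target <-> isomer of the product; starting material + catalyst intermediate A -> catalyst intermediate B; starting material + protic impurity -> quenched substrate
- additions bring no volume worth counting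

- oak: at 12 min raise the temperature by 10 K, then wait 12 min
- larch: at 12 min take out 90% of the target then present, then wait 12 min
- alder: change nothing and wait 12 min more
- maple: at 12 min add partner, 100% of the amount charged, then wait 12 min
- birch: at 12 min add free catalyst, 100% of the amount charged, then wait 12 min

- target, in percent of the starting material first charged, at 12 min
- what to do for the largest gain in target; "none" if nothing gains more than 2 percentage points (oak / larch / alder / maple / birch / none)
- target present, with what was taken out counted in, in percent of the starting material first charged, after larch
- target present, with what was taken out counted in, in percent of the starting material first charged, after maple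

Read the zeta tail from 4.00 min onward as an average P of 66.7%, let the protic impurity quench its whole charge, and assume that the rest of the starting material sits in the two tanks. I accept that assumption for a working number because the delta run, at 26 °C and on the same catalyst charge, read 0.450 mM of target against 0.333 mM in zeta. Define the resting split s as the fraction of the two tanks that is target, in thermodynamic control as the field says, and reckon it with q as the quenched share:

q = 2.00%

s = P / (1 − q) = 68.0%

Since the zeta tail stood flat by 4.00 min, a shorter time than the wait of 12 min, let the tanks level again after larch takes out w:

w = 60.0%

left in the tanks = 38.0%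

target with w counted in = w + s × left = 85.9%

With the starting material assumed gone, expect nothing from alder, birch or maple, and commit to 66.7% after each of them. To beat larch, oak needs a split of 87.6%, above the 68.0% reckoned at 20 °C, and on that gap commit to larch.

Your forecast gives 66% now, larch as the best move, 85% after larch and 66% after maple, on the ground that “A similar percentage yield regardless of loading, falling slightly on warming, points to target ⇌ isomer”; my figures run slightly higher, at 66.7% and 85.9%.

The flask gives 66.6% at 12 min, with larch as the best move at a gain of 19 percentage points, 85.7% after larch and 66.6% after maple.

    partner + free catalyst → catalyst intermediate A (k = 7860 L mol⁻¹ s⁻¹, Ea = 39.0 kJ mol⁻¹)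
    catalyst intermediate B → free catalyst + target (k = 2.58 s⁻¹, Ea = 79.0 kJ mol⁻¹)
    starting material + free catalyst → spent catalyst (k = 47.4 L mol⁻¹ s⁻¹, Ea = 51.0 kJ mol⁻¹)
    target ⇌ isomer of the product (K = 0.467, k = 0.0155 s⁻¹, Ea = 90.0 kJ mol⁻¹, ΔH = −30.0 kJ mol⁻¹)
    starting material + catalyst intermediate A → catalyst intermediate B (k = 11200 L mol⁻¹ s⁻¹, Ea = 29.0 kJ mol⁻¹)
    starting material + protic impurity → quenched substrate (k = 5200 L mol⁻¹ s⁻¹, Ea = 36.0 kJ mol⁻¹)
    (constants at 20 °C)

At 12.0 min this flask holds 0% starting material, 66.6% target and 31.1% isomer of the product, and the gain from larch reckons as w(1 − s), here 19 points. Take s to the flask charged with 1.2 mM of starting material, where 62.0% stays unreacted and 0.833% is quenched: its two tanks hold 37.2%, s of that is 25.3%, and that flask stands at 25.1% target.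

(The data come from a simulation for an exercise, noise included.)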